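**Plan**

1. Retrosynthetic cuts: (a) the three phenolic O–H bonds, carried as TIPS ethers; (b) C3–H, traced back to a C3–CO2allyl helper in β-keto ester 13; (c) C4=O, traced back to C4–OH; (d) ring C at C3–C4 (ring-closing aldol) and at O1–C2 (oxa-Michael), giving ring A salicylaldehyde 3 and ring B allyl 2-arylacrylate 10; (e) the two aryl–prenyl bonds and the ring B aryl–C3 bond, back to bromoarenes 1 and 4.
2. Enabling feature: C3 lies between the C4 carbonyl and the ring B ipso carbon C1', so an ester on C3 turns C2=C3 into an α-aryl acrylate. O1 sits on ring A ortho to the carbon bearing C4, so a salicylaldehyde delivers O1 to C2 and leaves the resulting C3 enolate one six-ring closure away from the formyl carbon C4.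
3. Forward order: ring A piece 3 (steps 1–2) and ring B piece 10 (steps 3–6) are made separately, both with the same 2,4-dioxygenated 5-prenyl pattern. Ring C, the only ring formed, arises in step 7; oxidation (step 8), decarboxylative protonation (step 9) and desilylation (step 10) follow.
4. Stereochemistry: the single stereocentre, C3 (S), is set in step 9 by enantioselective protonation of a palladium enolate under a chiral phosphinooxazoline ligand. The C3 and C4 centres formed in step 7 are uncontrolled and erased, and step 10 is buffered so that C3 is not epimerised.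

Key step: step 7

Remark: 1, 4, tributyl(3-methylbut-2-en-1-yl)stannane and diallyl oxalate are taken as catalogue chemicals; the sense of induction in step 9 is assumed, and the ligand antipode is to be used if the first run shows the opposite sense.

Abbreviations: prenyl = 3-methylbut-2-en-1-yl; allyl = prop-2-en-1-yl; TIPS = triisopropylsilyl; (R)-(CF3)3-t-BuPHOX = (R)-4-tert-butyl-2-{2-[bis(4-trifluoromethylphenyl)phosphanyl]-5-(trifluoromethyl)phenyl}-4,5-dihydrooxazole; chromane numbering O1, C2, C3, C4, C4a–C8a, ring B atoms primed.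

**Route**

Step 1
Reactants: 1 5-bromo-2,4-dihydroxybenzaldehyde
Product: 2 5-bromo-2-hydroxy-4-(triisopropylsilyloxy)benzaldehyde
Conditions: TIPSCl (1.05 equiv), imidazole (2.2 equiv), CH2Cl2, 0 °C to rt
Reagents that add atoms: triisopropylsilyl chloride, CC(C)[Si](Cl)(C(C)C)C(C)C
Why: The 2-hydroxyl is tied up in a hydrogen bond to the formyl oxygen and is the poorer nucleophile, so the bulky silyl chloride should take the 4-hydroxyl selectively (regioselective phenol silylation).

Step 2
Reactants: 2 5-bromo-2-hydroxy-4-(triisopropylsilyloxy)benzaldehyde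
Product: 3 2-hydroxy-5-prenyl-4-(triisopropylsilyloxy)benzaldehyde
Conditions: tributyl(prenyl)stannane (1.3 equiv), Pd(PPh3)4 (5 mol%), DMF, 90 °C
Reagents that add atoms: tributyl(3-methylbut-2-en-1-yl)stannane, CCCC[Sn](CCCC)(CCCC)CC=C(C)C
Why: Oxidative addition of zerovalent palladium into the aryl C–Br bond, transmetalation from the allylic stannane and reductive elimination at the less substituted allyl terminus should give the linear prenyl arene, and the free ortho-hydroxy aldehyde is tolerated (Stille coupling).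

Step 3
Reactants: 4 4,6-dibromobenzene-1,3-diol
Product: 5 1,5-dibromo-2,4-bis(triisopropylsilyloxy)benzene
Conditions: TIPSCl (2.4 equiv), imidazole (5 equiv), DMF, rt to 40 °C
Reagents that add atoms: triisopropylsilyl chloride, CC(C)[Si](Cl)(C(C)C)C(C)C
Why: Both phenols are silylated to remove the acidic protons before organolithium chemistry, and the bulky TIPS group is chosen because it resists ortho O-to-C silyl migration in the aryllithiums that follow (silyl ether formation).

Step 4
Reactants: 5 1,5-dibromo-2,4-bis(triisopropylsilyloxy)benzene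
Product: 7 1-bromo-5-prenyl-2,4-bis(triisopropylsilyloxy)benzene, via monolithiated arene 6 (not isolated)
Conditions: n-BuLi (1.0 equiv), THF, −78 °C; then CuBr·SMe2 (10 mol%), prenyl bromide (1.2 equiv), −78 to −20 °C
Reagents that add atoms: 1-bromo-3-methylbut-2-ene (prenyl bromide), CC(C)=CCBr
Why: Bromine–lithium exchange on the symmetric dibromide should stop after one bromine because the first aryl anion deactivates the ring, and copper-catalysed coupling of the aryllithium with prenyl bromide at its primary carbon gives the linear prenyl group (halogen–metal exchange followed by SN2 allylation).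

Step 5
Reactants: 7 1-bromo-5-prenyl-2,4-bis(triisopropylsilyloxy)benzene
Product: 9 allyl 2-oxo-2-[5-prenyl-2,4-bis(triisopropylsilyloxy)phenyl]acetate, via aryllithium 8 (not isolated)
Conditions: n-BuLi (1.05 equiv), THF, −78 °C; cannulated into diallyl oxalate (3 equiv), THF, −78 °C; aq. NH4Cl
Reagents that add atoms: diallyl oxalate, C=CCOC(=O)C(=O)OCC=C
Why: The second bromine–lithium exchange gives an aryllithium that, added inversely to excess oxalate diester at −78 °C, should be acylated only once because the tetrahedral adduct survives until the quench (aryllithium acylation to an α-keto ester).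

Step 6
Reactants: 9 allyl 2-oxo-2-[5-prenyl-2,4-bis(triisopropylsilyloxy)phenyl]acetate
Product: 10 allyl 2-[5-prenyl-2,4-bis(triisopropylsilyloxy)phenyl]prop-2-enoate
Conditions: Ph3PCH3Br (1.15 equiv), KHMDS (1.1 equiv), THF, 0 °C; then 9, −78 to 0 °C
Reagents that add atoms: methyltriphenylphosphonium bromide, C[P+](c1ccccc1)(c1ccccc1)c1ccccc1.[Br-]
Why: The keto carbonyl of the non-enolisable α-keto ester is far more electrophilic than the ester carbonyl, so a near-stoichiometric amount of the unstabilised ylide should methylenate it selectively to the 2-arylacrylate (Wittig olefination).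

Step 7
Reactants: 3 2-hydroxy-5-prenyl-4-(triisopropylsilyloxy)benzaldehyde; 10 allyl 2-[5-prenyl-2,4-bis(triisopropylsilyloxy)phenyl]prop-2-enoate
Product: 12 allyl 4-hydroxy-6-prenyl-3-[5-prenyl-2,4-bis(triisopropylsilyloxy)phenyl]-7-(triisopropylsilyloxy)chromane-3-carboxylate (racemic mixture of both C3/C4 diastereomers), via oxa-Michael adduct 11 (not isolated)
Conditions: Cs2CO3 (20 mol%), MeCN, 40 °C
Reagents that add atoms: none
Why: The caesium phenoxide of 3 adds through O1 to the unsubstituted acrylate carbon of 10 (the future C2), and the ester enolate thereby generated at C3 attacks the ortho formyl carbon (C4), forming the C3–C4 bond and closing ring C, after which the C4 alkoxide is protonated by a further molecule of 3 so that the base turns over. The closest known reaction type is the base-mediated domino oxa-Michael/aldol annulation of salicylaldehydes with acrylates and other electron-poor alkenes, which here stops at the aldol stage because C3 bears no hydrogen and water cannot be eliminated. Ring C closes in the favoured 6-(enolexo)-exo-trig mode. The two new stereocentres, quaternary C3 and carbinol C4, form without control as racemic diastereomers, which does not matter because C4 becomes a carbonyl in step 8 and C3 is reset in step 9. The step needs O-attack at C2 followed by C–C closure to win over reversal to 3 and 10 and over oligomerisation of 10: the aryl and ester groups on C3 stabilise the transient enolate, the intramolecular six-ring aldol drains the reversible oxa-Michael equilibrium, and the catalytic amount of base leaves the product as the neutral alcohol instead of a retro-aldol-prone alkoxide.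

Step 8
Reactants: 12 allyl 4-hydroxy-6-prenyl-3-[5-prenyl-2,4-bis(triisopropylsilyloxy)phenyl]-7-(triisopropylsilyloxy)chromane-3-carboxylate
Product: 13 allyl 4-oxo-6-prenyl-3-[5-prenyl-2,4-bis(triisopropylsilyloxy)phenyl]-7-(triisopropylsilyloxy)chromane-3-carboxylate (racemic)
Conditions: Dess–Martin periodinane (1.5 equiv), CH2Cl2, 0 °C to rt
Reagents that add atoms: none
Why: The periodinane should oxidise the hindered secondary benzylic alcohol to the aryl ketone under near-neutral conditions that spare the prenyl alkenes, the silyl ethers and the allyl ester and avoid base-induced retro-aldol cleavage, and both diastereomers converge on one racemic β-keto ester (Dess–Martin oxidation).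

Step 9
Reactants: 13 allyl 4-oxo-6-prenyl-3-[5-prenyl-2,4-bis(triisopropylsilyloxy)phenyl]-7-(triisopropylsilyloxy)chromane-3-carboxylate
Product: 14 (3S)-6-prenyl-3-[5-prenyl-2,4-bis(triisopropylsilyloxy)phenyl]-7-(triisopropylsilyloxy)chroman-4-one
Conditions: Pd2(dba)3 (5 mol%), (R)-(CF3)3-t-BuPHOX (12.5 mol%), Meldrum's acid (2.5 equiv), 1,4-dioxane, 40 °C
Reagents that add atoms: none
Why: Zerovalent palladium ionises the allyl ester, the carboxylate loses CO2, and the resulting palladium enolate, whose faces are differentiated by the chiral phosphinooxazoline ligand and by the 2'-silyloxy group next to C1', is protonated at C3 by Meldrum's acid (which also takes up the allyl group) to set the (S)-centre under neutral conditions that should not epimerise the α-aryl ketone (enantioselective decarboxylative protonation).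

Step 10
Reactants: 14 (3S)-6-prenyl-3-[5-prenyl-2,4-bis(triisopropylsilyloxy)phenyl]-7-(triisopropylsilyloxy)chroman-4-one
Product: 15 (3S)-3-(2,4-dihydroxy-5-prenylphenyl)-7-hydroxy-6-prenylchroman-4-one (CNP0166009.1)
Conditions: TBAF (3.6 equiv), AcOH (3.6 equiv), THF, 0 °C
Reagents that add atoms: none
Why: Fluoride cleaves the three aryl O–Si bonds while the acetic acid buffer keeps the medium non-basic, so the enolisable C3 centre, the ortho-prenyl phenols and the chromanone ring should survive (buffered fluoride desilylation).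

**Compound list**

1 | 5-bromo-2,4-dihydroxybenzaldehyde | O=Cc1cc(Br)c(O)cc1O | starting material
2 | 5-bromo-2-hydroxy-4-(triisopropylsilyloxy)benzaldehyde | O=Cc1cc(Br)c(O[Si](C(C)C)(C(C)C)C(C)C)cc1O | intermediate
3 | 2-hydroxy-5-(3-methylbut-2-en-1-yl)-4-(triisopropylsilyloxy)benzaldehyde | O=Cc1cc(CC=C(C)C)c(O[Si](C(C)C)(C(C)C)C(C)C)cc1O | intermediate
4 | 4,6-dibromobenzene-1,3-diol | Oc1cc(O)c(Br)cc1Br | starting material
5 | 1,5-dibromo-2,4-bis(triisopropylsilyloxy)benzene | CC(C)[Si](Oc1cc(O[Si](C(C)C)(C(C)C)C(C)C)c(Br)cc1Br)(C(C)C)C(C)C | intermediate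
6 | [5-bromo-2,4-bis(triisopropylsilyloxy)phenyl]lithium (not isolated) | [Li]c1cc(Br)c(O[Si](C(C)C)(C(C)C)C(C)C)cc1O[Si](C(C)C)(C(C)C)C(C)C | intermediate
7 | 1-bromo-5-(3-methylbut-2-en-1-yl)-2,4-bis(triisopropylsilyloxy)benzene | Brc1cc(CC=C(C)C)c(O[Si](C(C)C)(C(C)C)C(C)C)cc1O[Si](C(C)C)(C(C)C)C(C)C | intermediate
8 | [5-(3-methylbut-2-en-1-yl)-2,4-bis(triisopropylsilyloxy)phenyl]lithium (not isolated) | [Li]c1cc(CC=C(C)C)c(O[Si](C(C)C)(C(C)C)C(C)C)cc1O[Si](C(C)C)(C(C)C)C(C)C | intermediate
9 | prop-2-en-1-yl 2-oxo-2-[5-(3-methylbut-2-en-1-yl)-2,4-bis(triisopropylsilyloxy)phenyl]acetate | C=CCOC(=O)C(=O)c1cc(CC=C(C)C)c(O[Si](C(C)C)(C(C)C)C(C)C)cc1O[Si](C(C)C)(C(C)C)C(C)C | intermediate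
10 | prop-2-en-1-yl 2-[5-(3-methylbut-2-en-1-yl)-2,4-bis(triisopropylsilyloxy)phenyl]prop-2-enoate | C=CCOC(=O)C(=C)c1cc(CC=C(C)C)c(O[Si](C(C)C)(C(C)C)C(C)C)cc1O[Si](C(C)C)(C(C)C)C(C)C | intermediate
11 | prop-2-en-1-yl 3-[2-formyl-4-(3-methylbut-2-en-1-yl)-5-(triisopropylsilyloxy)phenoxy]-2-[5-(3-methylbut-2-en-1-yl)-2,4-bis(triisopropylsilyloxy)phenyl]propanoate (racemic, not isolated) | O=Cc1cc(CC=C(C)C)c(O[Si](C(C)C)(C(C)C)C(C)C)cc1OCC(C(=O)OCC=C)c1cc(CC=C(C)C)c(O[Si](C(C)C)(C(C)C)C(C)C)cc1O[Si](C(C)C)(C(C)C)C(C)C | intermediate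
12 | prop-2-en-1-yl 4-hydroxy-6-(3-methylbut-2-en-1-yl)-3-[5-(3-methylbut-2-en-1-yl)-2,4-bis(triisopropylsilyloxy)phenyl]-7-(triisopropylsilyloxy)-3,4-dihydro-2H-chromene-3-carboxylate (racemic, both C3/C4 diastereomers) | C=CCOC(=O)C1(c2cc(CC=C(C)C)c(O[Si](C(C)C)(C(C)C)C(C)C)cc2O[Si](C(C)C)(C(C)C)C(C)C)COc2cc(O[Si](C(C)C)(C(C)C)C(C)C)c(CC=C(C)C)cc2C1O | intermediate
13 | prop-2-en-1-yl 6-(3-methylbut-2-en-1-yl)-3-[5-(3-methylbut-2-en-1-yl)-2,4-bis(triisopropylsilyloxy)phenyl]-4-oxo-7-(triisopropylsilyloxy)-3,4-dihydro-2H-chromene-3-carboxylate (racemic) | C=CCOC(=O)C1(c2cc(CC=C(C)C)c(O[Si](C(C)C)(C(C)C)C(C)C)cc2O[Si](C(C)C)(C(C)C)C(C)C)COc2cc(O[Si](C(C)C)(C(C)C)C(C)C)c(CC=C(C)C)cc2C1=O | intermediate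
14 | (3S)-6-(3-methylbut-2-en-1-yl)-3-[5-(3-methylbut-2-en-1-yl)-2,4-bis(triisopropylsilyloxy)phenyl]-7-(triisopropylsilyloxy)-2,3-dihydro-4H-chromen-4-one | CC(C)=CCc1cc2c(cc1O[Si](C(C)C)(C(C)C)C(C)C)OC[C@H](c1cc(CC=C(C)C)c(O[Si](C(C)C)(C(C)C)C(C)C)cc1O[Si](C(C)C)(C(C)C)C(C)C)C2=O | intermediate
15 | (3S)-3-[2,4-dihydroxy-5-(3-methylbut-2-en-1-yl)phenyl]-7-hydroxy-6-(3-methylbut-2-en-1-yl)-2,3-dihydro-4H-chromen-4-one (CNP0166009.1) | CC(C)=CCc1cc2c(cc1O)OC[C@H](c1cc(CC=C(C)C)c(O)cc1O)C2=O | target

**Step count and risks**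

Total steps: 10. Longest linear sequence: 8 steps (4 → 5 → 7 → 9 → 10 → 12 → 13 → 14 → 15, steps 3–10).

Steps most likely to fail:

Step 7. Both the oxa-Michael addition and the aldol closure at the congested, fully substituted C3 are reversible, so the sequence may drain back to 3 and 10, or 10 may oligomerise before ring closure. The fallback keeps the C3–C4 ring closure but uses carbonyl umpolung; it sets out from 7 (together with 3) and rejoins the route at 14. Bromide 7 is lithiated as in step 5 (via 8) and acylated with 2-chloro-N-methoxy-N-methylacetamide to give 2-chloro-1-[5-prenyl-2,4-bis(triisopropylsilyloxy)phenyl]ethan-1-one F1. Phenol 3 is O-alkylated with it (K2CO3, acetone) to give the keto aldehyde 2-{2-oxo-2-[5-prenyl-2,4-bis(triisopropylsilyloxy)phenyl]ethoxy}-5-prenyl-4-(triisopropylsilyloxy)benzaldehyde F2. A thiazolium-derived carbene (3-benzyl-5-(2-hydroxyethyl)-4-methylthiazolium chloride, Et3N, THF, 60 °C) then closes ring C by intramolecular crossed benzoin addition of the formyl carbon to the ketone, giving racemic 3-hydroxy-6-prenyl-3-[5-prenyl-2,4-bis(triisopropylsilyloxy)phenyl]-7-(triisopropylsilyloxy)chroman-4-one F3. SmI2 (THF–MeOH, −78 °C) cleaves the tertiary α-hydroxyl to give racemic 6-prenyl-3-[5-prenyl-2,4-bis(triisopropylsilyloxy)phenyl]-7-(triisopropylsilyloxy)chroman-4-one F4. This is converted into 14 through the cis alcohol (3S,4S)-6-prenyl-3-[5-prenyl-2,4-bis(triisopropylsilyloxy)phenyl]-7-(triisopropylsilyloxy)chroman-4-ol F5, exactly as in the fallback for step 9.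

Step 9. Facial discrimination in the protonation of the palladium enolate may be insufficient for this aryl group, or C-allylation of the enolate may compete with protonation. The fallback sets out from 13 and rejoins at 14. Non-selective deallylative decarboxylation (Pd(PPh3)4, morpholine, THF, rt) gives racemic 6-prenyl-3-[5-prenyl-2,4-bis(triisopropylsilyloxy)phenyl]-7-(triisopropylsilyloxy)chroman-4-one F4. Asymmetric transfer hydrogenation under dynamic kinetic resolution (RuCl(p-cymene)[(S,S)-TsDPEN], HCO2H/Et3N, EtOAc, 40 °C) follows: C3 epimerises through the enol while the matched enantiomer is reduced from the face anti to the aryl group. By analogy with aryl ketone reductions this should give the cis alcohol (3S,4S)-6-prenyl-3-[5-prenyl-2,4-bis(triisopropylsilyloxy)phenyl]-7-(triisopropylsilyloxy)chroman-4-ol F5. Dess–Martin oxidation of the C4 carbinol, which does not touch C3, returns 14.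

Step 2. Oxidative addition into the electron-rich, ortho-silyloxy aryl bromide may be slow, palladium-mediated allyl transfer to the free aldehyde may compete, or coupling may occur through the tertiary terminus of the stannane. The fallback installs the prenyl group before the formyl group without palladium; it sets out from 7 and rejoins at 3. Bromine–lithium exchange on 7 (n-BuLi, THF, −78 °C, via 8) and formylation with DMF give 5-prenyl-2,4-bis(triisopropylsilyloxy)benzaldehyde F6. TBAF (THF, 0 °C) removes both silyl groups to give 2,4-dihydroxy-5-prenylbenzaldehyde F7. Selective silylation of the 4-hydroxyl as in step 1 (TIPSCl, imidazole, CH2Cl2) returns 3.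

Further compounds
F1 | step 7 | 2-chloro-1-[5-(3-methylbut-2-en-1-yl)-2,4-bis(triisopropylsilyloxy)phenyl]ethan-1-one | O=C(CCl)c1cc(CC=C(C)C)c(O[Si](C(C)C)(C(C)C)C(C)C)cc1O[Si](C(C)C)(C(C)C)C(C)C
F2 | step 7 | 2-{2-oxo-2-[5-(3-methylbut-2-en-1-yl)-2,4-bis(triisopropylsilyloxy)phenyl]ethoxy}-5-(3-methylbut-2-en-1-yl)-4-(triisopropylsilyloxy)benzaldehyde | O=Cc1cc(CC=C(C)C)c(O[Si](C(C)C)(C(C)C)C(C)C)cc1OCC(=O)c1cc(CC=C(C)C)c(O[Si](C(C)C)(C(C)C)C(C)C)cc1O[Si](C(C)C)(C(C)C)C(C)C
F3 | step 7 | 3-hydroxy-6-(3-methylbut-2-en-1-yl)-3-[5-(3-methylbut-2-en-1-yl)-2,4-bis(triisopropylsilyloxy)phenyl]-7-(triisopropylsilyloxy)-2,3-dihydro-4H-chromen-4-one (racemic) | OC1(c2cc(CC=C(C)C)c(O[Si](C(C)C)(C(C)C)C(C)C)cc2O[Si](C(C)C)(C(C)C)C(C)C)COc2cc(O[Si](C(C)C)(C(C)C)C(C)C)c(CC=C(C)C)cc2C1=O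
F4 | step 9 | 6-(3-methylbut-2-en-1-yl)-3-[5-(3-methylbut-2-en-1-yl)-2,4-bis(triisopropylsilyloxy)phenyl]-7-(triisopropylsilyloxy)-2,3-dihydro-4H-chromen-4-one (racemic) | CC(C)=CCc1cc2c(cc1O[Si](C(C)C)(C(C)C)C(C)C)OCC(c1cc(CC=C(C)C)c(O[Si](C(C)C)(C(C)C)C(C)C)cc1O[Si](C(C)C)(C(C)C)C(C)C)C2=O
F5 | step 9 | (3S,4S)-6-(3-methylbut-2-en-1-yl)-3-[5-(3-methylbut-2-en-1-yl)-2,4-bis(triisopropylsilyloxy)phenyl]-7-(triisopropylsilyloxy)-3,4-dihydro-2H-chromen-4-ol | CC(C)=CCc1cc2c(cc1O[Si](C(C)C)(C(C)C)C(C)C)OC[C@H](c1cc(CC=C(C)C)c(O[Si](C(C)C)(C(C)C)C(C)C)cc1O[Si](C(C)C)(C(C)C)C(C)C)[C@@H]2O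
F6 | step 2 | 5-(3-methylbut-2-en-1-yl)-2,4-bis(triisopropylsilyloxy)benzaldehyde | O=Cc1cc(CC=C(C)C)c(O[Si](C(C)C)(C(C)C)C(C)C)cc1O[Si](C(C)C)(C(C)C)C(C)C
F7 | step 2 | 2,4-dihydroxy-5-(3-methylbut-2-en-1-yl)benzaldehyde | O=Cc1cc(CC=C(C)C)c(O)cc1O
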